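**Strategy.** Ring A is disconnected at C8–C8a so that its four contiguous oxygenated carbons C5, C6, C7 and C8 become the four carbons of a squarate, while ring C is carried intact as a 2-aryl-4-pyranone. One thermolysis opens a 4-hydroxycyclobutenone to a dienylketene that closes onto the pyranone C–H carbon, giving ring A with all four oxygens in place and already differentiated: C5 and C8 as free hydroxyls, C6 as methoxy, C7 as benzyloxy. The precursor is a 4-pyranonyl-4-hydroxycyclobutenone with methoxy beside the carbinol and benzyloxy beside the carbonyl; a squarate monoketal fixes that placement, and iodination of a dihydropyranone at its only enone α-carbon fixes the attachment point.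

Key step: step 8

Remark: the target is achiral; the stereocentres of 3, 4, 5, 12, 13 and 15 form racemic and are all erased on the way.
Remark: iodine is introduced on the 2,3-dihydropyranone, whose enone has a single α-carbon, because the aromatised pyranone offers two (C3 and C5) and would leave the regiochemistry open.

Step 1
Reactants: 1 4-methoxybenzaldehyde; 2 (E)-1-methoxy-3-(trimethylsilyloxy)buta-1,3-diene (Danishefsky's diene)
Product: 4 2-(4-methoxyphenyl)-2,3-dihydro-4H-pyran-4-one (racemic), via silyl enol ether cycloadduct 3 (not isolated)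
Conditions: ZnCl2, THF, rt; then TFA, CH2Cl2, 0 °C
Reagents that add atoms: none
Why: Lewis-acid-promoted hetero-Diels–Alder reaction of an aryl aldehyde with Danishefsky's diene, followed by acid-induced loss of methanol and of the silyl group, is the standard entry to 2-aryl-2,3-dihydro-4-pyranones; the one stereocentre forms racemic and disappears in step 3.

Step 2
Reactants: 4 2-(4-methoxyphenyl)-2,3-dihydro-4H-pyran-4-one
Product: 5 5-iodo-2-(4-methoxyphenyl)-2,3-dihydro-4H-pyran-4-one (racemic)
Conditions: I2, pyridine, CH2Cl2, 0 °C to rt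
Reagents that add atoms: iodine, II
Why: Johnson α-iodination of an enone: pyridine adds reversibly to the only β-carbon (C6), the resulting enolate is iodinated at C5 and pyridinium is expelled, so the halogen has a single possible position.

Step 3
Reactants: 5 5-iodo-2-(4-methoxyphenyl)-2,3-dihydro-4H-pyran-4-one
Product: 6 5-iodo-2-(4-methoxyphenyl)-4H-pyran-4-one
Conditions: DDQ, 1,4-dioxane, reflux
Reagents that add atoms: none
Why: DDQ dehydrogenation of the flavanone-to-flavone type: hydride is taken from the p-methoxybenzylic, oxygen-bearing C2–H and loss of a C3 proton gives the pyranone, while the vinyl iodide is inert to the quinone.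

Step 4
Reactants: 7 dimethyl squarate
Product: 8 2,3,4,4-tetramethoxycyclobut-2-en-1-one
Conditions: MeOSiMe3, TMSOTf (cat.), CH2Cl2, −78 °C to rt
Reagents that add atoms: methoxytrimethylsilane, CO[Si](C)(C)C
Why: Noyori-type ketalisation (alkoxysilane with catalytic silyl triflate) converts one squarate carbonyl into its dimethyl ketal; the second carbonyl, a vinylogous ester now flanked by a quaternary ketal carbon, should resist further ketalisation.

Step 5
Reactants: 8 2,3,4,4-tetramethoxycyclobut-2-en-1-one; 9 benzyl alcohol
Product: 10 3-(benzyloxy)-2,4,4-trimethoxycyclobut-2-en-1-one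
Conditions: BnOH (3 equiv), NaH (10 mol %), THF, 4 Å MS, 0 °C to rt
Reagents that add atoms: none
Why: Base-catalysed transetherification by conjugate addition–elimination: only the β-carbon (C3) of the vinylogous ester can accept benzyloxide, the C2 enol ether and the ketal are inert to alkoxide, and the sieves remove methanol to pull the equilibrium.

Step 6
Reactants: 6 5-iodo-2-(4-methoxyphenyl)-4H-pyran-4-one; 10 3-(benzyloxy)-2,4,4-trimethoxycyclobut-2-en-1-one
Product: 12 5-[3-(benzyloxy)-1-hydroxy-2,4,4-trimethoxycyclobut-2-en-1-yl]-2-(4-methoxyphenyl)-4H-pyran-4-one (racemic), via pyranonylmagnesium chloride 11 (not isolated)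
Conditions: iPrMgCl·LiCl, THF, −40 °C; then 10, −78 to −30 °C; aq. NH4Cl
Reagents that add atoms: none
Why: Iodine–magnesium exchange on α-iodo-β-oxy enones (iododioxinones, iodouracils, iodochromones) is fast at low temperature because the vinylogous ester carbonyl is a poor electrophile, and the alkenyl Grignard reagent then adds 1,2 to the only carbonyl of 10; the carbinol centre forms racemic and is erased in step 8.

Step 7
Reactants: 12 5-[3-(benzyloxy)-1-hydroxy-2,4,4-trimethoxycyclobut-2-en-1-yl]-2-(4-methoxyphenyl)-4H-pyran-4-one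
Product: 13 2-(benzyloxy)-4-hydroxy-3-methoxy-4-[6-(4-methoxyphenyl)-4-oxo-4H-pyran-3-yl]cyclobut-2-en-1-one (racemic)
Conditions: 0.5 M aq. HCl, THF, 0 °C
Reagents that add atoms: water, O
Why: Mild acetal hydrolysis: the ketal ionises to a cation stabilised by two alkoxy groups much more readily than the tertiary carbinol, which carries an electron-poor pyranonyl group, so the carbonyl is unveiled next to the benzyloxy carbon and the methoxy carbon stays next to the carbinol.

Step 8
Reactants: 13 2-(benzyloxy)-4-hydroxy-3-methoxy-4-[6-(4-methoxyphenyl)-4-oxo-4H-pyran-3-yl]cyclobut-2-en-1-one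
Product: 16 7-(benzyloxy)-5,8-dihydroxy-6-methoxy-2-(4-methoxyphenyl)-4H-chromen-4-one, via dienylketene 14 (not isolated), via cyclohexadienone tautomer 15 (not isolated)
Conditions: toluene (degassed), 110 °C, Ar
Reagents that add atoms: none
Why: Heating should trigger conrotatory 4π opening of the cyclobutenone C1–C4 bond, the donor hydroxyl turning outward and the pyranonyl inward, to give the (Z)-dienylketene 14 with its ketene carbon next to the pyranone C6–H. A thermal disrotatory 6π electrocyclisation then joins the ketene carbon (future C8) to that carbon (future C8a), closing ring A as cyclohexadienone 15, and enolisation of the C8a–H gives the aromatic hydroquinone 16. This is the Moore ring expansion of 4-hydroxy-4-aryl, heteroaryl or alkenyl cyclobutenones; the partner here is the C5=C6 bond of a 4-pyranone, which gives up less resonance energy than a benzene ring and keeps its vinylogous ester in 15. No stereocentre survives, since the carbinol centre is lost in the opening and the transient C8a centre of 15 on enolisation. The step needs outward rotation of the hydroxyl, which its donor character secures and the acceptor pyranonyl reinforces, and closure at C6, the only atom that completes a hexatriene (the pyranone carbonyl oxygen would need a seven-membered ring). Methoxy at C6 and benzyloxy at C7 follow from the placement fixed in steps 4 to 7.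

Step 9
Reactants: 16 7-(benzyloxy)-5,8-dihydroxy-6-methoxy-2-(4-methoxyphenyl)-4H-chromen-4-one
Product: 17 7-(benzyloxy)-5,6,8-trimethoxy-2-(4-methoxyphenyl)-4H-chromen-4-one
Conditions: MeI, K2CO3, DMF (degassed), 50 °C, Ar
Reagents that add atoms: iodomethane, CI
Why: Williamson methylation of both phenols, with warming for the chelated C5 hydroxyl; crude 16 should be used at once under argon so that the hydroquinone dianion is alkylated before it can be oxidised.

Step 10
Reactants: 17 7-(benzyloxy)-5,6,8-trimethoxy-2-(4-methoxyphenyl)-4H-chromen-4-one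
Product: 18 7-hydroxy-5,6,8-trimethoxy-2-(4-methoxyphenyl)-4H-chromen-4-one (7-hydroxy-4',5,6,8-tetramethoxyflavone)
Conditions: H2 (1 atm), 10% Pd/C, EtOAc/MeOH, rt
Reagents that add atoms: none
Why: Catalytic hydrogenolysis of the benzyl aryl ether; at ambient pressure and temperature the flavone C2=C3 bond and the aryl methyl ethers should be untouched.

**Compound list**

1 | 4-methoxybenzaldehyde | COc1ccc(C=O)cc1 | starting material
2 | (E)-1-methoxy-3-(trimethylsilyloxy)buta-1,3-diene | CO/C=C/C(=C)O[Si](C)(C)C | starting material
3 | 6-methoxy-2-(4-methoxyphenyl)-4-(trimethylsilyloxy)-3,6-dihydro-2H-pyran (racemic, cis/trans mixture) | COC1C=C(O[Si](C)(C)C)CC(c2ccc(OC)cc2)O1 | intermediate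
4 | 2-(4-methoxyphenyl)-2,3-dihydro-4H-pyran-4-one (racemic) | COc1ccc(C2CC(=O)C=CO2)cc1 | intermediate
5 | 5-iodo-2-(4-methoxyphenyl)-2,3-dihydro-4H-pyran-4-one (racemic) | COc1ccc(C2CC(=O)C(I)=CO2)cc1 | intermediate
6 | 5-iodo-2-(4-methoxyphenyl)-4H-pyran-4-one | COc1ccc(-c2cc(=O)c(I)co2)cc1 | intermediate
7 | dimethyl squarate | COC1=C(OC)C(=O)C1=O | starting material
8 | 2,3,4,4-tetramethoxycyclobut-2-en-1-one | COC1=C(OC)C(OC)(OC)C1=O | intermediate
9 | benzyl alcohol | OCc1ccccc1 | starting material
10 | 3-(benzyloxy)-2,4,4-trimethoxycyclobut-2-en-1-one | COC1=C(OCc2ccccc2)C(OC)(OC)C1=O | intermediate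
11 | [6-(4-methoxyphenyl)-4-oxo-4H-pyran-3-yl]magnesium chloride (LiCl complex) | COc1ccc(-c2cc(=O)c([Mg]Cl)co2)cc1 | intermediate
12 | 5-[3-(benzyloxy)-1-hydroxy-2,4,4-trimethoxycyclobut-2-en-1-yl]-2-(4-methoxyphenyl)-4H-pyran-4-one (racemic) | COC1=C(OCc2ccccc2)C(OC)(OC)C1(O)c1coc(-c2ccc(OC)cc2)cc1=O | intermediate
13 | 2-(benzyloxy)-4-hydroxy-3-methoxy-4-[6-(4-methoxyphenyl)-4-oxo-4H-pyran-3-yl]cyclobut-2-en-1-one (racemic) | O=C1C(OCc2ccccc2)=C(OC)C1(O)c1coc(-c2ccc(OC)cc2)cc1=O | intermediate
14 | (Z)-2-(benzyloxy)-4-hydroxy-3-methoxy-4-[6-(4-methoxyphenyl)-4-oxo-4H-pyran-3-yl]buta-1,3-dien-1-one | O=C=C(OCc1ccccc1)/C(OC)=C(/O)c1coc(-c2ccc(OC)cc2)cc1=O | intermediate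
15 | 7-(benzyloxy)-5-hydroxy-6-methoxy-2-(4-methoxyphenyl)-8aH-chromene-4,8-dione (racemic) | COc1ccc(C2=CC(=O)C3=C(O)C(OC)=C(OCc4ccccc4)C(=O)C3O2)cc1 | intermediate
16 | 7-(benzyloxy)-5,8-dihydroxy-6-methoxy-2-(4-methoxyphenyl)-4H-chromen-4-one | COc1ccc(-c2cc(=O)c3c(O)c(OC)c(OCc4ccccc4)c(O)c3o2)cc1 | intermediate
17 | 7-(benzyloxy)-5,6,8-trimethoxy-2-(4-methoxyphenyl)-4H-chromen-4-one | COc1ccc(-c2cc(=O)c3c(OC)c(OC)c(OCc4ccccc4)c(OC)c3o2)cc1 | intermediate
18 | 7-hydroxy-5,6,8-trimethoxy-2-(4-methoxyphenyl)-4H-chromen-4-one | COc1ccc(-c2cc(=O)c3c(OC)c(OC)c(O)c(OC)c3o2)cc1 | target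

**Total step count:** 10.
**Longest linear sequence:** 8 steps (steps 1, 2, 3, 6, 7, 8, 9, 10, from 4-methoxybenzaldehyde).

**Steps most likely to fail**

Step 8. After ring opening the ketene may be captured by the neighbouring hydroxyl (lactonisation to a butenolide if the hydroxyl turns inward), or the electron-rich hydroquinone may be oxidised to the quinone during heating and isolation. The fallback sets out from 13: the tertiary hydroxyl is methylated (MeI, Ag2O, MeCN, rt) to 2-(benzyloxy)-3,4-dimethoxy-4-[6-(4-methoxyphenyl)-4-oxo-4H-pyran-3-yl]cyclobut-2-en-1-one F1, which has no hydroxyl to trap the ketene. Thermolysis of this ether (toluene, 110 °C) should give 7-(benzyloxy)-8-hydroxy-5,6-dimethoxy-2-(4-methoxyphenyl)-4H-chromen-4-one F2, a monophenol and therefore much less prone to oxidation. Methylation of its single hydroxyl under the conditions of step 9 comes back to the route at 17.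

Step 6. The magnesiated pyranone may fragment by β-elimination of the ring oxygen, iPrMgCl may attack the pyranone before exchange, or benzyloxide may be displaced at C3 of 10 in place of carbonyl addition. The fallback sets out from 6 and 10 and joins them by a Nozaki–Hiyama–Kishi coupling (CrCl2, catalytic NiCl2, DMF, rt). The alkenylchromium species is non-basic, adds only 1,2 and is generated in the presence of the strained, reactive cyclobutenone carbonyl. The coupling comes back to the route at 12 and makes no new compound.

Step 3. Hydride abstraction from the electron-poor iodo enone may be slow, so that prolonged heating with DDQ erodes the material. The fallback sets out from 5: the α'-enolate (LiN(SiMe3)2, THF, −78 °C) is selenated with PhSeCl to 5-iodo-2-(4-methoxyphenyl)-3-(phenylselanyl)-2,3-dihydro-4H-pyran-4-one F3, with selenium trans to the aryl group. Oxidation (H2O2, pyridine, CH2Cl2, 0 °C) then triggers selenoxide syn-elimination toward the C2–H and comes back to the route at 6.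

**Further compounds**

F1 | step 8 | 2-(benzyloxy)-3,4-dimethoxy-4-[6-(4-methoxyphenyl)-4-oxo-4H-pyran-3-yl]cyclobut-2-en-1-one (racemic) | O=C1C(OCc2ccccc2)=C(OC)C1(OC)c1coc(-c2ccc(OC)cc2)cc1=O
F2 | step 8 | 7-(benzyloxy)-8-hydroxy-5,6-dimethoxy-2-(4-methoxyphenyl)-4H-chromen-4-one | COc1ccc(-c2cc(=O)c3c(OC)c(OC)c(OCc4ccccc4)c(O)c3o2)cc1
F0 | step 6 | none | none
F3 | step 3 | 5-iodo-2-(4-methoxyphenyl)-3-(phenylselanyl)-2,3-dihydro-4H-pyran-4-one (racemic, trans) | COc1ccc(C2OC=C(I)C(=O)C2[Se]c2ccccc2)cc1
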